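(The numbers were set for the occasion; the rest is arithmetic.)

The pitfall is to read slow addition as a favour to rings whichever partner is dosed: violet and amber both feed over 20 h, yet in amber the second end groups sit in the flask decaying while the first end groups trickle in.

| flask | first end groups | second end groups | protic impurity | time | remark |
|---|---|---|---|---|---|
| grey | 0.25 M | 0.225 M | 5.00 mM | 30 h | everything together at the start |
| violet | 0.25 M | 0.225 M (fed, over 20 h) | 5.00 mM | 30 h | all else is in the flask from the start; the feed brings no volume worth counting |
| red | 0.25 M (fed, over 2.0 h) | 0.225 M | 5.00 mM | 30 h | all else is in the flask from the start; the feed brings no volume worth counting |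
| amber | 0.25 M (fed, over 20 h) | 0.225 M | 5.00 mM | 30 h | all else is in the flask from the start; the feed brings no volume worth counting |

- the flask that comes out highest in amount of rings, in percent of the first end groups charged; "all alike" if 1.5 percentage points covers them all (grey / violet / red / amber / all alike)
- amount of rings at the end, in percent of the first end groups charged, grey
- amount of rings at the end, in percent of the first end groups charged, violet
- amount of rings at the end, in percent of the first end groups charged, red
- amount of rings at the end, in percent of the first end groups charged, amber

- amounts and yields of links count crystals too
- given per volume of solution although it is solid: crystals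
- run time (grey): 30 h

    first end groups + second end groups → links (k1 = 0.039 M⁻¹ min⁻¹)
    first end groups + second end groups → rings, rate k2*[first end groups] as long as [second end groups] is above zero (k2 = 0.011 min⁻¹)
    crystals ⇌ links, rate k3*(cs3 - [links]) while solid is left; crystals form when [links] > cs3 (cs3 = 0.18 M, k3 = 0.21 min⁻¹)
    second end groups → decomposed reagent (k4 = 0.0020 min⁻¹)
    second end groups + protic impurity → quenched reagent (k5 = 0.54 M⁻¹ min⁻¹)

So I hold two rates against each other: what decay takes from the full charge of second end groups, 0.0270 M h⁻¹, and what the feed of first end groups in amber demands, 0.0125 M h⁻¹. At the full charge decay is faster than the demand, and their ratio is the waiting ratio 2.16, for which one is the even case. If each fed first end group reacts at once and takes one second end group, the second end groups last until this fraction of the feed has come: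

used fraction = ln(one + waiting ratio) ÷ (decay constant × feed time) = 47.9%

Rings and links split evenly where second end groups stand at 1.25 of their charge, and I take the mean level as half the charge:

ring share = 71.5%

For amber I then reckon 34.3%. For red, with a waiting ratio of 0.216, I reckon 58.3%. Grey has no feed, and I drop its decay, since the half-life of first end groups by the link step, 1.3 h, is shorter than the 5.8 h of decay, which gives 64.3%. In violet the feed of second end groups, 0.0113 M h⁻¹, stays below the ring rate I reckon for the end of the feed, 0.0165 M h⁻¹, so I take these second end groups, the limiting reagent, as used up by the ring step as they come, which gives 90.0%. My pick is violet.

The forecast named violet, with grey 60.5%, violet 90%, red 53.5% and amber 37%, holding that "starving the flask of second end groups (violet) sends nearly every fed group into rings".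

The flask gives violet as highest, with grey 60.1%, violet 90.0%, red 55.4% and amber 34.5%. In amber, 87% of the decay up to the asked time is done by 6.00 h, and at 30.0 h 43.5% of the first end groups charged have reacted, against the used fraction of 47.9%. The neighbour of amber with 0.15 M of first end groups has a waiting ratio of 3.60, which with the same ring share gives 45.5%, and at 30.0 h that flask holds 46.9% of its own first end groups charged as rings.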